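**Plan**

- Retrosynthesis: cut ring B C4'–C7' (Suzuki coupling), then C9–O and C8–H (back to a C8=C9 aryl enol ether with an Si–H group on O7), then C8=C9 (methylenation of an aryl ester carbonyl), the ring B O–C8 acyl bond, and last ring A C1–C7 (aryllithium plus oxalate).
- Forward: ring A glyoxylic acid, its ring B aryl ester, the C7 carbinol, the 1-aryloxyvinyl carbinol, the O7–SiMe2H ether, the 1,2-oxasilolane (the only ring made, opened again by oxidation), the 7,9-diol, the propenyl side chain, desilylation.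
- Feature used: C8 carries H, the ring B aryloxy oxygen and C9H2OH next to the C7 carbinol, i.e. the anti-Markovnikov hydrate of a 1-aryloxyvinyl carbinol. A silicon hydride held on O7 can therefore reach C9 through a five-membered ring and place H on C8.
- Stereochemistry: C7 (R) from asymmetric transfer hydrogenation of the α-keto ester; C8 (R) from C7 by 1,2-induction in the tethered hydrosilylation (cis ring = threo); the E alkene is carried in by the boronate.

Key step: step 10

Remark: ring A is the 4-hydroxy-3,5-dimethoxyphenyl ring and ring B the 2,6-dimethoxyphenoxy ring; C7, C8 and C9 are the carbinol, ether and hydroxymethyl carbons of the chain. The (S,S)-configured ruthenium catalyst is assumed to give the R carbinol, as it does for aryl ketones of the benzil type.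

**Route**

Step 1
Reactants: 1 4-bromo-2,6-dimethoxyphenol
Product: 2 (4-bromo-2,6-dimethoxyphenoxy)triisopropylsilane
Conditions: TIPSCl, imidazole, DMF, 25 °C
Reagents that add atoms: chlorotriisopropylsilane, CC(C)[Si](Cl)(C(C)C)C(C)C
Why: Imidazole-promoted silyl ether formation on the phenol; the triisopropylsilyl ether, shielded by both ortho methoxy groups, should tolerate the organolithium, carbonate, peroxide and phosphate conditions ahead and leave only with fluoride at the end.

Step 2
Reactants: 2 (4-bromo-2,6-dimethoxyphenoxy)triisopropylsilane; 3 diethyl oxalate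
Product: 5 ethyl 2-[3,5-dimethoxy-4-(triisopropylsilyloxy)phenyl]-2-oxoacetate, via the aryllithium 4 (not isolated)
Conditions: n-BuLi, THF, −78 °C; cannulated into 3 (2 equiv), THF, −78 °C; AcOH quench at −78 °C
Reagents that add atoms: none
Why: Bromine–lithium exchange followed by inverse addition to excess oxalate diester is the standard acylation route to aryl glyoxylates, because the tetrahedral lithium alkoxide persists at −78 °C until the acid quench and so blocks a second addition.

Step 3
Reactants: 5 ethyl 2-[3,5-dimethoxy-4-(triisopropylsilyloxy)phenyl]-2-oxoacetate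
Product: 6 2-[3,5-dimethoxy-4-(triisopropylsilyloxy)phenyl]-2-oxoacetic acid
Conditions: LiOH (1.1 equiv), THF/H2O, 0 °C; then 1 M HCl to pH 2
Reagents that add atoms: lithium hydroxide, [Li+].[OH-]
Why: Saponification of an α-keto ester is fast at 0 °C because of the adjacent ketone, so one equivalent of hydroxide should cleave the ethyl ester before the hindered aryl silyl ether is touched.

Step 4
Reactants: 6 2-[3,5-dimethoxy-4-(triisopropylsilyloxy)phenyl]-2-oxoacetic acid; 1 4-bromo-2,6-dimethoxyphenol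
Product: 8 (4-bromo-2,6-dimethoxyphenyl) 2-[3,5-dimethoxy-4-(triisopropylsilyloxy)phenyl]-2-oxoacetate, via the glyoxyloyl chloride 7 (not isolated)
Conditions: (COCl)2, DMF (cat.), CH2Cl2, 0 → 25 °C, evaporation; then 1, Et3N, DMAP (cat.), CH2Cl2, 0 °C
Reagents that add atoms: none
Why: Acid chloride formation under Vilsmeier catalysis and DMAP-assisted esterification of the hindered phenol bring the ring B oxygen onto the future C8 by an acyl substitution instead of an etherification at a secondary carbon.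

Step 5
Reactants: 8 (4-bromo-2,6-dimethoxyphenyl) 2-[3,5-dimethoxy-4-(triisopropylsilyloxy)phenyl]-2-oxoacetate
Product: 9 (4-bromo-2,6-dimethoxyphenyl) (2R)-2-[3,5-dimethoxy-4-(triisopropylsilyloxy)phenyl]-2-hydroxyacetate
Conditions: RuCl(p-cymene)[(S,S)-TsDPEN] (1 mol%), HCO2H/Et3N (5:2), CH2Cl2, 0 → 25 °C
Reagents that add atoms: none
Why: Noyori–Ikariya asymmetric transfer hydrogenation delivers hydride and proton in an outer-sphere six-membered transition state with ring A next to the η6-p-cymene ligand, so the (S,S) catalyst should set C7 as R, and the acidic formate medium should spare the aryl ester.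

Step 6
Reactants: 9 (4-bromo-2,6-dimethoxyphenyl) (2R)-2-[3,5-dimethoxy-4-(triisopropylsilyloxy)phenyl]-2-hydroxyacetate
Product: 10 (4-bromo-2,6-dimethoxyphenyl) (2R)-2-[3,5-dimethoxy-4-(triisopropylsilyloxy)phenyl]-2-(trimethylsilyloxy)acetate
Conditions: TMSCl, imidazole, CH2Cl2, 0 °C; used after filtration through neutral alumina
Reagents that add atoms: chlorotrimethylsilane, C[Si](C)(C)Cl
Why: Silyl ether formation masks the C7 hydroxyl, which would otherwise consume the titanium reagent, with the smallest silyl group so that the ester carbonyl stays accessible.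

Step 7
Reactants: 10 (4-bromo-2,6-dimethoxyphenyl) (2R)-2-[3,5-dimethoxy-4-(triisopropylsilyloxy)phenyl]-2-(trimethylsilyloxy)acetate
Product: 11 [(1R)-2-(4-bromo-2,6-dimethoxyphenoxy)-1-[3,5-dimethoxy-4-(triisopropylsilyloxy)phenyl]prop-2-enoxy]trimethylsilane
Conditions: Cp2TiMe2 (3 equiv), toluene, 70 °C, dark; then pentane, filtration through basic alumina
Reagents that add atoms: dimethyltitanocene Cp2TiMe2, C[Ti](C)(C1C=CC=C1)C1C=CC=C1
Why: Petasis methylenation: thermolysis of Cp2TiMe2 gives the titanocene methylidene, which adds [2+2] to the ester carbonyl and cycloreverts to the aryl enol ether and titanocene oxide, a non-basic carbonyl olefination known for aryl esters and α-silyloxy esters that should leave C7, the aryl bromide and both silyl ethers alone.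

Step 8
Reactants: 11 [(1R)-2-(4-bromo-2,6-dimethoxyphenoxy)-1-[3,5-dimethoxy-4-(triisopropylsilyloxy)phenyl]prop-2-enoxy]trimethylsilane
Product: 12 (1R)-2-(4-bromo-2,6-dimethoxyphenoxy)-1-[3,5-dimethoxy-4-(triisopropylsilyloxy)phenyl]prop-2-en-1-ol
Conditions: K2CO3 (0.2 equiv), MeOH, 0 °C; chromatography on Et3N-deactivated silica
Reagents that add atoms: none
Why: Carbonate-catalysed methanolysis (silyl ether solvolysis) removes the labile alkyl trimethylsilyl ether under basic conditions that neither hydrolyse the acid-sensitive aryl enol ether nor reach the hindered aryl triisopropylsilyl ether.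

Step 9
Reactants: 12 (1R)-2-(4-bromo-2,6-dimethoxyphenoxy)-1-[3,5-dimethoxy-4-(triisopropylsilyloxy)phenyl]prop-2-en-1-ol
Product: 13 [(1R)-2-(4-bromo-2,6-dimethoxyphenoxy)-1-[3,5-dimethoxy-4-(triisopropylsilyloxy)phenyl]prop-2-enoxy]dimethylsilane
Conditions: (HMe2Si)2NH (neat), 25 → 50 °C; volatiles removed in vacuo
Reagents that add atoms: 1,1,3,3-tetramethyldisilazane, C[SiH](C)N[SiH](C)C
Why: O-Silylation by alcoholysis of the disilazane installs the Si–H tether with ammonia as the only coproduct, so no amine salt remains to inhibit the platinum catalyst and the crude silyl ether can be used directly.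

Step 10
Reactants: 13 [(1R)-2-(4-bromo-2,6-dimethoxyphenoxy)-1-[3,5-dimethoxy-4-(triisopropylsilyloxy)phenyl]prop-2-enoxy]dimethylsilane
Product: 14 (4S,5R)-4-(4-bromo-2,6-dimethoxyphenoxy)-5-[3,5-dimethoxy-4-(triisopropylsilyloxy)phenyl]-2,2-dimethyl-1,2-oxasilolane (4,5-cis)
Conditions: Pt2[(CH2=CHSiMe2)2O]3 (0.5 mol% Pt), toluene (0.05 M), 25 → 50 °C
Reagents that add atoms: none
Why: The Si–H bond adds oxidatively to zerovalent platinum, the tethered C8=C9 enol ether coordinates, hydride migrates to C8 and C9–Si reductive elimination releases the ring (Chalk–Harrod mechanism). The closest known reaction type is the platinum-catalysed intramolecular hydrosilylation of O-dimethylsilyl derivatives of α-hydroxy enol ethers and 2-substituted allylic alcohols, which after oxidation gives 2,3-syn 1,3-diol units. The 1,2-oxasilolane closes in the 5-endo-trig mode, because the two-atom O–Si tether can reach only the terminal carbon C9 without forming a four-membered ring. The new stereocenter C8 is controlled by C7: allylic 1,2-strain holds the C7–H bond near the alkene plane beside the bulky ring B aryloxy group, so O7 with its silicon–platinum unit lies over one alkene face and ring A over the other, and hydride arrives from the tether side, anti to ring A. Aryl and aryloxy groups therefore end cis on the ring, which is the threo (7R,8R) relationship. The step needs anti-Markovnikov regiochemistry and this facial selectivity; the first is secured by the tether length and by dilution against intermolecular addition, the second by the C7 stereocenter, and the neutral catalyst keeps acid away from the enol ether.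

Step 11
Reactants: 14 (4S,5R)-4-(4-bromo-2,6-dimethoxyphenoxy)-5-[3,5-dimethoxy-4-(triisopropylsilyloxy)phenyl]-2,2-dimethyl-1,2-oxasilolane
Product: 15 (1R,2R)-2-(4-bromo-2,6-dimethoxyphenoxy)-1-[3,5-dimethoxy-4-(triisopropylsilyloxy)phenyl]propane-1,3-diol
Conditions: 30% H2O2, KHCO3, MeOH/THF (1:1), 25 → 40 °C
Reagents that add atoms: hydrogen peroxide, OO
Why: Tamao oxidation: hydroperoxide adds to the alkoxy-activated silicon, C9 migrates from silicon to oxygen and the silyl ethers are hydrolysed, which turns C9–Si into C9–OH without touching C8; the fluoride-free bicarbonate variant is chosen to keep the aryl silyl ether and to disfavour β-elimination of the ring B aryloxide.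

Step 12
Reactants: 15 (1R,2R)-2-(4-bromo-2,6-dimethoxyphenoxy)-1-[3,5-dimethoxy-4-(triisopropylsilyloxy)phenyl]propane-1,3-diol; 16 (E)-3-(tert-butyldimethylsilyloxy)prop-1-enylboronic acid pinacol ester
Product: 17 (1R,2R)-2-[4-[(E)-3-(tert-butyldimethylsilyloxy)prop-1-enyl]-2,6-dimethoxyphenoxy]-1-[3,5-dimethoxy-4-(triisopropylsilyloxy)phenyl]propane-1,3-diol
Conditions: Pd(OAc)2 (3 mol%), SPhos (6 mol%), K3PO4, THF/H2O (10:1), 50 °C
Reagents that add atoms: none
Why: Suzuki–Miyaura coupling of the unhindered aryl bromide with the (E)-alkenyl boronate proceeds with retention of alkene geometry, and the electron-rich biarylphosphine should allow oxidative addition of the electron-rich ring to zerovalent palladium at a temperature the free diol and the aryl silyl ether tolerate.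

Step 13
Reactants: 17 (1R,2R)-2-[4-[(E)-3-(tert-butyldimethylsilyloxy)prop-1-enyl]-2,6-dimethoxyphenoxy]-1-[3,5-dimethoxy-4-(triisopropylsilyloxy)phenyl]propane-1,3-diol
Product: 18 (1R,2R)-1-(4-hydroxy-3,5-dimethoxyphenyl)-2-[4-[(E)-3-hydroxyprop-1-enyl]-2,6-dimethoxyphenoxy]propane-1,3-diol
Conditions: Bu4NF, AcOH, THF, 0 → 25 °C
Reagents that add atoms: none
Why: Fluoride desilylation cleaves both the alkyl tert-butyldimethylsilyl ether and the aryl triisopropylsilyl ether, and the acetic acid buffer should keep the liberated para-hydroxybenzyl alcohol from forming a quinone methide that would scramble C7.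

**Compound list**

1 | 4-bromo-2,6-dimethoxyphenol | COc1cc(Br)cc(OC)c1O | starting material
2 | (4-bromo-2,6-dimethoxyphenoxy)triisopropylsilane | COc1cc(Br)cc(OC)c1O[Si](C(C)C)(C(C)C)C(C)C | intermediate
3 | diethyl oxalate | CCOC(=O)C(=O)OCC | starting material
4 | [3,5-dimethoxy-4-(triisopropylsilyloxy)phenyl]lithium | [Li]c1cc(OC)c(O[Si](C(C)C)(C(C)C)C(C)C)c(OC)c1 | intermediate (not isolated)
5 | ethyl 2-[3,5-dimethoxy-4-(triisopropylsilyloxy)phenyl]-2-oxoacetate | CCOC(=O)C(=O)c1cc(OC)c(O[Si](C(C)C)(C(C)C)C(C)C)c(OC)c1 | intermediate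
6 | 2-[3,5-dimethoxy-4-(triisopropylsilyloxy)phenyl]-2-oxoacetic acid | OC(=O)C(=O)c1cc(OC)c(O[Si](C(C)C)(C(C)C)C(C)C)c(OC)c1 | intermediate
7 | 2-[3,5-dimethoxy-4-(triisopropylsilyloxy)phenyl]-2-oxoacetyl chloride | ClC(=O)C(=O)c1cc(OC)c(O[Si](C(C)C)(C(C)C)C(C)C)c(OC)c1 | intermediate (not isolated)
8 | (4-bromo-2,6-dimethoxyphenyl) 2-[3,5-dimethoxy-4-(triisopropylsilyloxy)phenyl]-2-oxoacetate | COc1cc(C(=O)C(=O)Oc2c(OC)cc(Br)cc2OC)cc(OC)c1O[Si](C(C)C)(C(C)C)C(C)C | intermediate
9 | (4-bromo-2,6-dimethoxyphenyl) (2R)-2-[3,5-dimethoxy-4-(triisopropylsilyloxy)phenyl]-2-hydroxyacetate | COc1cc([C@@H](O)C(=O)Oc2c(OC)cc(Br)cc2OC)cc(OC)c1O[Si](C(C)C)(C(C)C)C(C)C | intermediate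
10 | (4-bromo-2,6-dimethoxyphenyl) (2R)-2-[3,5-dimethoxy-4-(triisopropylsilyloxy)phenyl]-2-(trimethylsilyloxy)acetate | COc1cc([C@@H](O[Si](C)(C)C)C(=O)Oc2c(OC)cc(Br)cc2OC)cc(OC)c1O[Si](C(C)C)(C(C)C)C(C)C | intermediate
11 | [(1R)-2-(4-bromo-2,6-dimethoxyphenoxy)-1-[3,5-dimethoxy-4-(triisopropylsilyloxy)phenyl]prop-2-enoxy]trimethylsilane | COc1cc([C@@H](O[Si](C)(C)C)C(=C)Oc2c(OC)cc(Br)cc2OC)cc(OC)c1O[Si](C(C)C)(C(C)C)C(C)C | intermediate
12 | (1R)-2-(4-bromo-2,6-dimethoxyphenoxy)-1-[3,5-dimethoxy-4-(triisopropylsilyloxy)phenyl]prop-2-en-1-ol | COc1cc([C@@H](O)C(=C)Oc2c(OC)cc(Br)cc2OC)cc(OC)c1O[Si](C(C)C)(C(C)C)C(C)C | intermediate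
13 | [(1R)-2-(4-bromo-2,6-dimethoxyphenoxy)-1-[3,5-dimethoxy-4-(triisopropylsilyloxy)phenyl]prop-2-enoxy]dimethylsilane | COc1cc([C@@H](O[SiH](C)C)C(=C)Oc2c(OC)cc(Br)cc2OC)cc(OC)c1O[Si](C(C)C)(C(C)C)C(C)C | intermediate
14 | (4S,5R)-4-(4-bromo-2,6-dimethoxyphenoxy)-5-[3,5-dimethoxy-4-(triisopropylsilyloxy)phenyl]-2,2-dimethyl-1,2-oxasilolane (4,5-cis) | COc1cc([C@H]2O[Si](C)(C)C[C@H]2Oc3c(OC)cc(Br)cc3OC)cc(OC)c1O[Si](C(C)C)(C(C)C)C(C)C | intermediate
15 | (1R,2R)-2-(4-bromo-2,6-dimethoxyphenoxy)-1-[3,5-dimethoxy-4-(triisopropylsilyloxy)phenyl]propane-1,3-diol | COc1cc([C@@H](O)[C@@H](CO)Oc2c(OC)cc(Br)cc2OC)cc(OC)c1O[Si](C(C)C)(C(C)C)C(C)C | intermediate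
16 | (E)-3-(tert-butyldimethylsilyloxy)prop-1-enylboronic acid pinacol ester | CC(C)(C)[Si](C)(C)OC/C=C/B1OC(C)(C)C(C)(C)O1 | starting material
17 | (1R,2R)-2-[4-[(E)-3-(tert-butyldimethylsilyloxy)prop-1-enyl]-2,6-dimethoxyphenoxy]-1-[3,5-dimethoxy-4-(triisopropylsilyloxy)phenyl]propane-1,3-diol | COc1cc([C@@H](O)[C@@H](CO)Oc2c(OC)cc(/C=C/CO[Si](C)(C)C(C)(C)C)cc2OC)cc(OC)c1O[Si](C(C)C)(C(C)C)C(C)C | intermediate
18 | (1R,2R)-1-(4-hydroxy-3,5-dimethoxyphenyl)-2-[4-[(E)-3-hydroxyprop-1-enyl]-2,6-dimethoxyphenoxy]propane-1,3-diol (threo) | COc1cc([C@@H](O)[C@@H](CO)Oc2c(OC)cc(/C=C/CO)cc2OC)cc(OC)c1O | target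

**Step count and risks**

Total step count: 13. Longest linear sequence: 13 steps (1 to 18); 1 enters twice, and 3 and 16 are commercial.

Step 7. What may go wrong: the titanium methylidene may add too slowly to the hindered, α-branched aryl ester, so that thermal decay of the reagent, loss of the trimethylsilyl group and decomposition of the enol ether on titanium residues win. The fallback leaves the route at 1 and at the aryllithium 4 and returns at 12; it builds the enol ether by methylenation next to a ketone instead of at an ester carbonyl. Phenol 1 is alkylated with 2-chloro-N-methoxy-N-methylacetamide (K2CO3, DMF) to give 2-(4-bromo-2,6-dimethoxyphenoxy)-N-methoxy-N-methylacetamide F1. Acylation of 4 by F1 (THF, −78 °C) gives 2-(4-bromo-2,6-dimethoxyphenoxy)-1-[3,5-dimethoxy-4-(triisopropylsilyloxy)phenyl]ethan-1-one F2. Mannich-type α-methylenation (paraformaldehyde, i-Pr2NH·CF3CO2H, THF, reflux) should give 2-(4-bromo-2,6-dimethoxyphenoxy)-1-[3,5-dimethoxy-4-(triisopropylsilyloxy)phenyl]prop-2-en-1-one F3. Corey–Bakshi–Shibata reduction (the 2-methyl-CBS-oxazaborolidine enantiomer that delivers the R carbinol, BH3·SMe2, toluene, −40 °C), with the branched 1-aryloxyvinyl group expected to act as the larger ketone substituent, would then give 12 for step 9; this last reduction is the least certain part of the fallback.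

Step 10. What may go wrong: hydride delivery may not discriminate the two alkene faces well enough, the alkylplatinum intermediate may lose the ring B aryloxide by β-elimination, or intermolecular hydrosilylation may compete. The fallback leaves the route at 1 and 4 and returns at 15; both stereocenters are set by an auxiliary-controlled syn-aldol reaction (Evans aldol). Phenol 1 with chloroacetic acid (NaOH, H2O, reflux) gives (4-bromo-2,6-dimethoxyphenoxy)acetic acid F4. DCC/DMAP coupling with (S)-4-benzyloxazolidin-2-one gives (4S)-4-benzyl-3-[2-(4-bromo-2,6-dimethoxyphenoxy)acetyl]oxazolidin-2-one F5. Formylation of 4 with DMF gives 3,5-dimethoxy-4-(triisopropylsilyloxy)benzaldehyde F6. F5 with Bu2BOTf and i-Pr2NEt (CH2Cl2, −78 → 0 °C) gives the dibutylboron (Z)-enolate F7, which adds to F6. After pH 7 buffer/H2O2 work-up this should give (4S)-4-benzyl-3-[(2S,3R)-2-(4-bromo-2,6-dimethoxyphenoxy)-3-[3,5-dimethoxy-4-(triisopropylsilyloxy)phenyl]-3-hydroxypropanoyl]oxazolidin-2-one F8. LiBH4 (THF, MeOH, 0 °C) removes the auxiliary reductively and gives 15.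

Step 5. What may go wrong: the activated aryl ester may be cleaved or transesterified in the amine–formate medium, and enantioselectivity may be eroded on so electrophilic a ketone. The fallback leaves the route at 5, uses 1 again and returns at 10; C7 is set on the ethyl ester before ring B is attached. Hydrogenation of 5 over cinchonidine-modified Pt/Al2O3 (H2, AcOH; Orito reaction) should give ethyl (2R)-2-[3,5-dimethoxy-4-(triisopropylsilyloxy)phenyl]-2-hydroxyacetate F9. LiOH (THF/H2O, 0 °C) gives (2R)-2-[3,5-dimethoxy-4-(triisopropylsilyloxy)phenyl]-2-hydroxyacetic acid F10. TMSCl with pyridine gives trimethylsilyl (2R)-2-[3,5-dimethoxy-4-(triisopropylsilyloxy)phenyl]-2-(trimethylsilyloxy)acetate F11. (COCl)2 with catalytic DMF converts the silyl ester under neutral conditions into (2R)-2-[3,5-dimethoxy-4-(triisopropylsilyloxy)phenyl]-2-(trimethylsilyloxy)acetyl chloride F12. Acylation of 1 (pyridine, CH2Cl2, −20 °C) gives 10.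

**Further compounds**

F1 | step 7 | 2-(4-bromo-2,6-dimethoxyphenoxy)-N-methoxy-N-methylacetamide | CON(C)C(=O)COc1c(OC)cc(Br)cc1OC
F2 | step 7 | 2-(4-bromo-2,6-dimethoxyphenoxy)-1-[3,5-dimethoxy-4-(triisopropylsilyloxy)phenyl]ethan-1-one | COc1cc(C(=O)COc2c(OC)cc(Br)cc2OC)cc(OC)c1O[Si](C(C)C)(C(C)C)C(C)C
F3 | step 7 | 2-(4-bromo-2,6-dimethoxyphenoxy)-1-[3,5-dimethoxy-4-(triisopropylsilyloxy)phenyl]prop-2-en-1-one | COc1cc(C(=O)C(=C)Oc2c(OC)cc(Br)cc2OC)cc(OC)c1O[Si](C(C)C)(C(C)C)C(C)C
F4 | step 10 | (4-bromo-2,6-dimethoxyphenoxy)acetic acid | OC(=O)COc1c(OC)cc(Br)cc1OC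
F5 | step 10 | (4S)-4-benzyl-3-[2-(4-bromo-2,6-dimethoxyphenoxy)acetyl]oxazolidin-2-one | O=C(COc1c(OC)cc(Br)cc1OC)N1[C@@H](Cc2ccccc2)COC1=O
F6 | step 10 | 3,5-dimethoxy-4-(triisopropylsilyloxy)benzaldehyde | COc1cc(C=O)cc(OC)c1O[Si](C(C)C)(C(C)C)C(C)C
F7 | step 10 | dibutylboron (Z)-enolate of F5 | CCCCB(CCCC)O/C(=C\Oc1c(OC)cc(Br)cc1OC)N1[C@@H](Cc2ccccc2)COC1=O
F8 | step 10 | (4S)-4-benzyl-3-[(2S,3R)-2-(4-bromo-2,6-dimethoxyphenoxy)-3-[3,5-dimethoxy-4-(triisopropylsilyloxy)phenyl]-3-hydroxypropanoyl]oxazolidin-2-one | COc1cc([C@@H](O)[C@@H](C(=O)N2[C@@H](Cc3ccccc3)COC2=O)Oc2c(OC)cc(Br)cc2OC)cc(OC)c1O[Si](C(C)C)(C(C)C)C(C)C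
F9 | step 5 | ethyl (2R)-2-[3,5-dimethoxy-4-(triisopropylsilyloxy)phenyl]-2-hydroxyacetate | COc1cc([C@@H](O)C(=O)OCC)cc(OC)c1O[Si](C(C)C)(C(C)C)C(C)C
F10 | step 5 | (2R)-2-[3,5-dimethoxy-4-(triisopropylsilyloxy)phenyl]-2-hydroxyacetic acid | COc1cc([C@@H](O)C(O)=O)cc(OC)c1O[Si](C(C)C)(C(C)C)C(C)C
F11 | step 5 | trimethylsilyl (2R)-2-[3,5-dimethoxy-4-(triisopropylsilyloxy)phenyl]-2-(trimethylsilyloxy)acetate | COc1cc([C@@H](O[Si](C)(C)C)C(=O)O[Si](C)(C)C)cc(OC)c1O[Si](C(C)C)(C(C)C)C(C)C
F12 | step 5 | (2R)-2-[3,5-dimethoxy-4-(triisopropylsilyloxy)phenyl]-2-(trimethylsilyloxy)acetyl chloride | COc1cc([C@@H](O[Si](C)(C)C)C(Cl)=O)cc(OC)c1O[Si](C(C)C)(C(C)C)C(C)C
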